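**Retrosynthetic overview**

1. Target 9 ⇒ its 7-O-pivalate 8 (ester methanolysis, same pot).
2. Key disconnection: lactone C–O bond O1–C2 of the pyranone ring (ring C) ⇒ phenol 7 attacking the carbonyl of a benzofuranone (O→O acyl transfer, five- to six-membered lactone).
3. C8–C(CH3)2 bond ⇒ [3,3] shift of a prenyl group carried by the future ring oxygen O1 (benzylidene lactone 6), so that only C8 can receive it.
4. C3=C4 ⇒ Knoevenagel condensation of aldehyde 4 with 6-hydroxybenzofuran-2(3H)-one 5.
5. 4 ⇒ 1 by 4-O-pivaloylation and 2-O-prenylation (two C–O bonds). Rings A and B are bought; ring C is the only ring formed and closes last.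

Assumption: the target has no stereocentre and no stereogenic double bond, so it is achiral and needs no enantiocontrol; 1, 3 and 5 are taken from supplier catalogues.

**Route**

Step 1
Reactants: 1 2,4-dihydroxy-6-methoxybenzaldehyde
Product: 2 4-formyl-3-hydroxy-5-methoxyphenyl 2,2-dimethylpropanoate
Conditions: PivCl (1.05 equiv), Et3N (1.2 equiv), CH2Cl2, −20 to 0 °C
Reagents that add atoms: pivaloyl chloride, CC(C)(C)C(Cl)=O
Why: Selective O-acylation of a phenol with an acid chloride: the 4-OH is the more acidic, unchelated phenol, whereas the 2-OH is held in a hydrogen bond to the formyl group and is shielded from the bulky acyl chloride.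

Step 2
Reactants: 2 4-formyl-3-hydroxy-5-methoxyphenyl 2,2-dimethylpropanoate; 3 prenyl bromide (1-bromo-3-methylbut-2-ene)
Product: 4 4-formyl-3-methoxy-5-[(3-methylbut-2-en-1-yl)oxy]phenyl 2,2-dimethylpropanoate
Conditions: K2CO3 (1.5 equiv), DMF, 40 °C
Reagents that add atoms: none
Why: Williamson ether synthesis (SN2 of the phenoxide on the primary allylic bromide) at the only free phenol, which puts the prenyl group on the oxygen that later becomes the ring oxygen O1, while the hindered pivalate resists acyl transfer.

Step 3
Reactants: 4 4-formyl-3-methoxy-5-[(3-methylbut-2-en-1-yl)oxy]phenyl 2,2-dimethylpropanoate; 5 6-hydroxybenzofuran-2(3H)-one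
Product: 9 3-(2,4-dihydroxyphenyl)-7-hydroxy-5-methoxy-8-(2-methylbut-3-en-2-yl)-2H-chromen-2-one (target), via Knoevenagel adduct 6 (not isolated), via Claisen phenol 7 (not isolated), via coumarin pivalate 8 (not isolated)
Conditions: 5 (1.1 equiv), Et3N (0.5 equiv), 4 Å molecular sieves, N,N-diethylaniline, argon, 80 °C; then sealed tube, 185 °C; then K2CO3 (3 equiv), MeOH, 25 °C; cold dilute aqueous HCl work-up
Reagents that add atoms: none
Why: Proposed new method: a Claisen-triggered lactone ring expansion, in which Knoevenagel condensation of the acidic CH2 of 5 with 4 gives benzylidene lactone 6, the aromatic Claisen rearrangement ([3,3]) of its aryl prenyl ether at 185 °C goes to the only free ortho carbon and builds the quaternary 2-methylbut-3-en-2-yl group while unmasking phenol 7, and this phenol (after amine-mediated E/Z equilibration) attacks the lactone carbonyl and expels the ring B phenoxide, so that the coumarin C–O bond forms and the new phenol is trapped before it can cyclise onto the new alkene, after which K2CO3/MeOH cleaves the pivalate; the closest known reaction types are the tandem Claisen rearrangement/Wittig olefination/lactonisation of 2-(allyloxy)benzaldehydes to 8-substituted coumarins and the base-mediated rearrangement of 3-(2-hydroxybenzylidene)benzofuran-2(3H)-ones to 3-(2-hydroxyphenyl)coumarins, and no stereocentre is formed.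

**Compound list**

1 | 2,4-dihydroxy-6-methoxybenzaldehyde | COc1cc(O)cc(O)c1C=O | starting material
2 | 4-formyl-3-hydroxy-5-methoxyphenyl 2,2-dimethylpropanoate | COc1cc(OC(=O)C(C)(C)C)cc(O)c1C=O | intermediate
3 | prenyl bromide (1-bromo-3-methylbut-2-ene) | CC(C)=CCBr | starting material
4 | 4-formyl-3-methoxy-5-[(3-methylbut-2-en-1-yl)oxy]phenyl 2,2-dimethylpropanoate | COc1cc(OC(=O)C(C)(C)C)cc(OCC=C(C)C)c1C=O | intermediate
5 | 6-hydroxybenzofuran-2(3H)-one | O=C1Cc2ccc(O)cc2O1 | starting material
6 | Knoevenagel adduct: 4-[(E)-(6-hydroxy-2-oxo-1-benzofuran-3(2H)-ylidene)methyl]-3-methoxy-5-[(3-methylbut-2-en-1-yl)oxy]phenyl 2,2-dimethylpropanoate (E isomer drawn; E and Z interconvert under the amine) | COc1cc(OC(=O)C(C)(C)C)cc(OCC=C(C)C)c1/C=C2/C(=O)Oc3cc(O)ccc23 | intermediate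
7 | Claisen phenol: 4-[(Z)-(6-hydroxy-2-oxo-1-benzofuran-3(2H)-ylidene)methyl]-3-hydroxy-5-methoxy-2-(2-methylbut-3-en-2-yl)phenyl 2,2-dimethylpropanoate (Z isomer drawn, the geometry that lactonises) | COc1cc(OC(=O)C(C)(C)C)c(C(C)(C)C=C)c(O)c1/C=C2\C(=O)Oc3cc(O)ccc23 | intermediate
8 | coumarin pivalate: 3-(2,4-dihydroxyphenyl)-5-methoxy-8-(2-methylbut-3-en-2-yl)-2-oxo-2H-chromen-7-yl 2,2-dimethylpropanoate | C=CC(C)(C)c1c(OC(=O)C(C)(C)C)cc(OC)c2cc(-c3ccc(O)cc3O)c(=O)oc12 | intermediate
9 | 3-(2,4-dihydroxyphenyl)-7-hydroxy-5-methoxy-8-(2-methylbut-3-en-2-yl)-2H-chromen-2-one | C=CC(C)(C)c1c(O)cc(OC)c2cc(-c3ccc(O)cc3O)c(=O)oc12 | target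

**Step count and risks**

Total step count: 3. Longest linear sequence: 3 steps (1 → 2 → 4 → 9).

Steps most likely to fail, most risky first:

Step 3 (the proposed new cascade). Three things can go wrong:
- Benzylidene lactone 6 holds an s-cis enone next to the prenyl alkene, so an intramolecular hetero-Diels–Alder or ene cyclisation could outrun the [3,3] shift.
- The Knoevenagel condensation of the 2,6-dialkoxy aldehyde may be slow.
- The pivalate may scramble onto the ring B phenols at 185 °C.

Fallback, known chemistry only: set out from 4 and separate the events. Heating 4 alone in N,N-diethylaniline at 185 °C gives the aromatic Claisen product with no enone present; the unmasked phenol is parked in a hydrogen bond to the formyl group. This is 4-formyl-3-hydroxy-5-methoxy-2-(2-methylbut-3-en-2-yl)phenyl 2,2-dimethylpropanoate F1. Condensation of F1 with 5 (Et3N, EtOH, 80 °C; Knoevenagel condensation, then lactone rearrangement through 7) gives 8, which is isolated here. The fallback comes back to the route at 8, and K2CO3/MeOH then gives 9.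

Step 2 (alkylation of the chelated phenol beside an aryl ester). Phenoxide-mediated pivaloyl transfer or cleavage under carbonate would send the prenyl group to O4, and the chelated 2-OH may alkylate slowly.

Fallback: set out from 1 and give up delivery from O1. Alkylating the free, more acidic 4-OH of 1 with 3 (K2CO3, acetone, 56 °C) gives 2-hydroxy-6-methoxy-4-[(3-methylbut-2-en-1-yl)oxy]benzaldehyde F2. Condensation and lactone rearrangement with 5 (Et3N, EtOH, 80 °C) gives 3-(2,4-dihydroxyphenyl)-5-methoxy-7-[(3-methylbut-2-en-1-yl)oxy]-2H-chromen-2-one F3. A thermal Claisen rearrangement (N,N-diethylaniline, 190 °C) then moves the prenyl group from O7 to C8, the position favoured for 7-allyloxycoumarins. The fallback comes back to the route at 9.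

Step 1 (site-selective monoacylation). Bis-acylation or acylation at the 2-OH would lower the yield.

Fallback: set out from 1 and acylate exhaustively (PivCl 2.5 equiv, Et3N, DMAP, CH2Cl2, 25 °C) to 4-formyl-5-methoxy-1,3-phenylene bis(2,2-dimethylpropanoate) F4. The ortho ester alone is then removed by aldehyde-assisted methanolysis (hemiacetal neighbouring-group participation; Et3N, MeOH, 0 °C); the para ester lacks this assistance. The fallback comes back to the route at 2.

**Further compounds**

F1 | step 3 | 4-formyl-3-hydroxy-5-methoxy-2-(2-methylbut-3-en-2-yl)phenyl 2,2-dimethylpropanoate | COc1cc(OC(=O)C(C)(C)C)c(C(C)(C)C=C)c(O)c1C=O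
F2 | step 2 | 2-hydroxy-6-methoxy-4-[(3-methylbut-2-en-1-yl)oxy]benzaldehyde | COc1cc(OCC=C(C)C)cc(O)c1C=O
F3 | step 2 | 3-(2,4-dihydroxyphenyl)-5-methoxy-7-[(3-methylbut-2-en-1-yl)oxy]-2H-chromen-2-one | COc1cc(OCC=C(C)C)cc2oc(=O)c(-c3ccc(O)cc3O)cc12
F4 | step 1 | 4-formyl-5-methoxy-1,3-phenylene bis(2,2-dimethylpropanoate) | COc1cc(OC(=O)C(C)(C)C)cc(OC(=O)C(C)(C)C)c1C=O
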